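(The data are simulated with constants of no real substance; scatter was added.)

1. The leftover that started me was the 5.6 % of electrophile still present in the elm run at 10.0 d, and I wanted to know what a new flask would keep.

| flask | electrophile | solid nucleophile | remark | time |
|---|---|---|---|---|
| larch | 0.54 M | 2.4 M | run made earlier |  |
| elm | 1.2 M | 2.4 M | run made earlier |  |
| flask | 0.80 M | 2.40 M |  | 10 d |

- larch (time / d: electrophile / %, target / %): 0.500: 93.2, 3.5; 1.67: 70.7, 27.2; 3.00: 45.6, 54.8; 4.00: 30.3, 69.7; 6.00: 6.5, 89.8; 8.00: 1.4, 97.3; 10.0: 0, 99.2
- elm (time / d: electrophile / %, target / %): 0.500: 96.3, 5.0; 1.67: 82.7, 17.5; 3.00: 68.0, 31.2; 4.00: 55.3, 43.4; 6.00: 33.9, 64.1; 8.00: 19.0, 80.5; 10.0: 5.6, 92.7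

(each reading ± 1 percentage point)

- at the start none of the solid nucleophile is in solution
- the earlier runs do not show how much of nucleophile is bound; that part of a forecast is a guess

- part of the electrophile that has reacted at 10 d
- share of free nucleophile in free nucleophile and protonated nucleophile together, at 10 d

2. The runs looked contradictory: elm held twice the electrophile of larch, yet from 0.500 d to 4.00 d it lost 0.141 M d⁻¹ against 0.0970 M d⁻¹ in larch, a factor of 1.45.

3. Because the loss grew less than the charge, I read it as a feed from the solid nucleophile, which both runs received alike and which starts undissolved.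

4. Taking the slower feed, that of larch, for the new flask, I reckoned that its charge goes at 0.121 d⁻¹, and this clearing rate adds up over 10 d to 1.21 charges, more than the whole charge, so I expected very little electrophile to remain.

5. The forecast gave 99 % reacted and a free share of 60 %, the first on “supply from the solid limiting the reaction”, the second declared a guess.

6. The flask gave 99.1 % reacted and a free share of 41.8 %, which is 18 percentage points below the forecast. That share had already stood at 40.5 % at 1.00 d and 40.8 % at 5.00 d. The clearing rate reckons 60.5 % used at 5.00 d, and the flask had used more, 70.3 %.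

    electrophile + nucleophile → acid set free + target (k = 0.380 L mol⁻¹ h⁻¹)
    nucleophile + acid set free ⇌ protonated nucleophile, settled at all times (K = 140 L mol⁻¹)
    2 electrophile → self-condensation product (k = 2.30 × 10⁻⁵ L mol⁻¹ h⁻¹)
    solid nucleophile ⇌ nucleophile, rate k4*(cs4 - [nucleophile]) while solid is left; crystals form when [nucleophile] > cs4 (solubility = 0.150 M, k = 0.0450 h⁻¹)
    crystals ⇌ acid set free, rate k5*(cs5 - [acid set free]) while solid is left; crystals form when [acid set free] > cs5 (solubility = 10.0 mM, k = 9.50 h⁻¹)

7. In a neighbour flask charged with 0.60 M of solid nucleophile, that charge equals 75.0 % of the electrophile, which the clearing rate reaches in 6.18 d, sooner than 10 d. That neighbour gave 75.1 % reacted, with solid nucleophile the limiting reagent, 0.069 % of it remaining.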